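The 1,2‑dioxane is cut at its fully substituted carbon C6, which carries O1 and sits between a C1–C5 head and a C7‑to‑phenyl tail of similar size. In one operation a racemic C3 hydroperoxy ketal bearing a 2‑(silylmethyl)allyl unit is exchanged onto the C6 dimethyl ketal of the citronellal‑derived tail, and Lewis‑acid ionisation lets the allylsilane capture the C6 peroxycarbenium ion: C6–O1 and C5–C6 form and the ring closes, leaving a C4 methylene. C3 anomerisation, diimide reduction and hydrolysis then set C4 and C3.

Key step: step 11

Remark: atoms are numbered along the chain from the carboxyl carbon (C1) to C16; the ring oxygen on C6 is O1 and that on C3 is O2.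
Remark: nothing in either fragment can bias the faces of the C6 cation with respect to remote C8, so the ring should form in both absolute senses in similar amounts. Structures from the cyclisation onward show the series with the target configuration at C6; its diastereomeric partner (ring centres inverted, C8 unchanged) is removed by preparative HPLC after the diimide step.

Step 1
Reactants: 1 ethyl 2-[(trimethylsilyl)methyl]prop-2-enoate
Product: 2 2-[(trimethylsilyl)methyl]prop-2-enoic acid
Conditions: LiOH, THF/H2O, 0 °C → rt; 1 M HCl to pH 3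
Reagents that add atoms: lithium hydroxide, [Li+].[OH-]
Why: Ester saponification (BAC2); the α‑substituted acrylate should hydrolyse without conjugate addition, and the allylsilane is inert because loss of silicon would give a cross‑conjugated, unstabilised allyl anion.

Step 2
Reactants: 2 2-[(trimethylsilyl)methyl]prop-2-enoic acid
Product: 4 methyl 3-oxo-4-[(trimethylsilyl)methyl]pent-4-enoate, via acyl imidazole 3 (not isolated)
Conditions: CDI, THF, rt; then Mg(O2CCH2CO2Me)2, THF, rt; 1 M HCl work‑up
Reagents that add atoms: magnesium bis(methyl malonate), [Mg+2].[O-]C(=O)CC(=O)OC.[O-]C(=O)CC(=O)OC; 1,1'-carbonyldiimidazole, O=C(n1ccnc1)n1ccnc1 (imidazolyl group of intermediate 3 only)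
Why: Masamune–Brooks homologation: the acyl imidazole C‑acylates the magnesium malonate half‑ester chelate under neutral conditions and the acyl malonate decarboxylates on acidification, which avoids the basic or hot conditions that would invite Michael addition to the α‑methylene ketone.

Step 3
Reactants: 4 methyl 3-oxo-4-[(trimethylsilyl)methyl]pent-4-enoate
Product: 6 methyl 3-hydroperoxy-3-methoxy-4-[(trimethylsilyl)methyl]pent-4-enoate (racemic, fragment 1), via dimethyl ketal 5 (not isolated)
Conditions: HC(OMe)3, MeOH, CSA (5 mol%), 0 °C → rt; volatiles removed below 20 °C; then anhydrous ethereal H2O2 (3 equiv), Et2O, 0 °C; NaHCO3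
Reagents that add atoms: trimethyl orthoformate, COC(OC)OC; hydrogen peroxide, OO
Why: Orthoformate ketalisation of the keto tautomer followed by acid‑catalysed perhydrolysis (ketal to hydroperoxy ketal exchange): hydrogen peroxide, the stronger α‑effect nucleophile, should capture the C3 oxocarbenium ion at the oxygen‑bearing carbon under kinetic control at low temperature, and telescoping avoids loss of methanol from 5 on silica; C3 forms racemic, which is immaterial.

Step 4
Reactants: 7 (R)-citronellal, (3R)-3,7-dimethyloct-6-enal
Product: 8 (4R)-4,8-dimethylnon-7-en-2-ol (both C2 epimers)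
Conditions: MeMgBr, Et2O, 0 °C; aq. NH4Cl
Reagents that add atoms: methylmagnesium bromide, C[Mg]Br
Why: Grignard addition to the aldehyde; the stereocentre of citronellal is not enolisable and the new carbinol centre is destroyed in step 5.

Step 5
Reactants: 8 (4R)-4,8-dimethylnon-7-en-2-ol
Product: 9 (4R)-4,8-dimethylnon-7-en-2-one
Conditions: Dess–Martin periodinane, NaHCO3, CH2Cl2, rt
Reagents that add atoms: none
Why: Dess–Martin oxidation of the secondary alcohol under buffered, neutral conditions that leave the trisubstituted alkene and the β‑stereocentre untouched.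

Step 6
Reactants: 9 (4R)-4,8-dimethylnon-7-en-2-one
Product: 10 (6R)-8,8-dimethoxy-2,6-dimethylnon-2-ene
Conditions: HC(OMe)3, MeOH, PPTS (cat.), rt; Et3N
Reagents that add atoms: trimethyl orthoformate, COC(OC)OC
Why: Acid‑catalysed ketalisation with the orthoformate as water scavenger installs the dimethyl ketal that the key step needs and protects the ketone during chain extension; the mild acid should not engage the remote alkene.

Step 7
Reactants: 10 (6R)-8,8-dimethoxy-2,6-dimethylnon-2-ene
Product: 12 (4R)-6,6-dimethoxy-4-methylheptanal, via secondary ozonide 11 (not isolated)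
Conditions: O3, NaHCO3 (solid), CH2Cl2, −78 °C; then PPh3, −78 °C → rt
Reagents that add atoms: ozone, [O-][O+]=O
Why: Ozonolysis of the electron‑rich trisubstituted alkene with reductive work‑up of the ozonide by triphenylphosphine gives the aldehyde; the bicarbonate buffer keeps the ketal intact.

Step 8
Reactants: 13 (5-bromopentyl)benzene
Product: 14 triphenyl(5-phenylpentyl)phosphonium bromide
Conditions: PPh3, MeCN, reflux
Reagents that add atoms: triphenylphosphine, c1ccc(cc1)P(c1ccccc1)c1ccccc1
Why: SN2 quaternisation of triphenylphosphine by the primary bromide.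

Step 9
Reactants: 12 (4R)-6,6-dimethoxy-4-methylheptanal; 14 triphenyl(5-phenylpentyl)phosphonium bromide
Product: 16 (4R,7Z)-2,2-dimethoxy-4-methyl-12-phenyldodec-7-ene, via phosphorus ylide 15 (not isolated)
Conditions: 14, NaN(SiMe3)2, THF, 0 °C; then 12, −78 °C → rt
Reagents that add atoms: none
Why: Wittig olefination with a non‑stabilised ylide, expected to be Z‑selective, although the geometry is irrelevant because the alkene is hydrogenated next; the basic medium is harmless to the ketal.

Step 10
Reactants: 16 (4R,7Z)-2,2-dimethoxy-4-methyl-12-phenyldodec-7-ene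
Product: 17 (4R)-2,2-dimethoxy-4-methyl-12-phenyldodecane (fragment 2)
Conditions: H2 (1 atm), Pd/C, EtOAc, Et3N (trace), rt
Reagents that add atoms: none
Why: Heterogeneous hydrogenation of the disubstituted alkene; the arene and the ketal should survive under slightly basic conditions at one atmosphere.

Step 11
Reactants: 6 methyl 3-hydroperoxy-3-methoxy-4-[(trimethylsilyl)methyl]pent-4-enoate (1.4 equiv); 17 (4R)-2,2-dimethoxy-4-methyl-12-phenyldodecane
Product: 19 methyl 2-[(3S,6S)-3-methoxy-6-methyl-4-methylidene-6-[(2R)-2-methyl-10-phenyldecyl]-1,2-dioxan-3-yl]acetate, via mixed peroxy ketal 18 (not isolated)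
Conditions: PPTS (10 mol%), 5 Å MS, CH2Cl2, 0 °C → rt; filtered and concentrated; then TMSOTf (0.5 equiv), 2,6-di-tert-butyl-4-methylpyridine, CH2Cl2 (0.01 M), −78 °C; Et3N
Reagents that add atoms: none
Why: Acid‑catalysed ketal exchange (loss of methanol through the C6 oxocarbenium ion) joins the hydroperoxide oxygen of 6 to C6 as O1 and gives bis‑ketal peroxide 18; the silyl triflate then removes the C6 methoxy group as MeOSiMe3, the peroxycarbenium ion is attacked by the γ‑carbon (C5) of the allylsilane, and the β‑silyl cation collapses with loss of silicon to the exocyclic C4 methylene (intramolecular Hosomi–Sakurai capture of a peroxycarbenium ion). The closest known reaction type is the Lewis‑acid cyclisation of allylsilane‑tethered monoperoxy ketals to 1,2‑dioxanes, the peroxide counterpart of the silyl‑modified Sakurai tetrahydropyran synthesis. The 1,2‑dioxane closes in the 6‑endo‑trig mode through a chair, with both alkene carbons C4 and C5 and the C6=O1 cation inside the new ring. C6 is set only relative to C3: methoxy axial (anomeric) and the C7 chain equatorial on the E‑peroxycarbenium ion should favour the 3S,6S relationship shown, modestly at best because methyl and CH2R differ little in size, and remote C8 exerts no control, so the ring‑inverted series forms alongside. The step needs ionisation at C6 rather than C3, secured by the electron‑withdrawing CH2CO2Me group on C3, the non‑chelating silyl triflate and low temperature. It also needs ring closure to beat oligomerisation and protodesilylation, secured by high dilution, the six‑membered transition state and the hindered base.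

Step 12
Reactants: 19 methyl 2-[(3S,6S)-3-methoxy-6-methyl-4-methylidene-6-[(2R)-2-methyl-10-phenyldecyl]-1,2-dioxan-3-yl]acetate
Product: 20 methyl 2-[(3R,6S)-3-methoxy-6-methyl-4-methylidene-6-[(2R)-2-methyl-10-phenyldecyl]-1,2-dioxan-3-yl]acetate
Conditions: CSA (10 mol%), MeOH, 0 °C → rt; Et3N; SiO2 chromatography, recovered 19 resubmitted
Reagents that add atoms: methanol, CO
Why: Acid‑catalysed ketal anomerisation through the ring peroxycarbenium ion equilibrates 19 with 20; both anomers keep the methoxy group axial and differ only in whether the C6 methyl or the C7 chain is axial, so similar amounts are expected, and 20 is taken on because it alone places the C7 chain axial, where it can direct the reduction in step 13.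

Step 13
Reactants: 20 methyl 2-[(3R,6S)-3-methoxy-6-methyl-4-methylidene-6-[(2R)-2-methyl-10-phenyldecyl]-1,2-dioxan-3-yl]acetate
Product: 21 methyl 2-[(3R,4R,6S)-3-methoxy-4,6-dimethyl-6-[(2R)-2-methyl-10-phenyldecyl]-1,2-dioxan-3-yl]acetate
Conditions: 2-nitrobenzenesulfonyl hydrazide (NBSH), Et3N, CH2Cl2, rt; preparative HPLC
Reagents that add atoms: none
Why: Diimide reduction (concerted syn transfer of two hydrogens, O–O bond untouched, base‑buffered so C3 does not anomerise): in the chair of 20 with axial methoxy, the axial C7 chain on C6 screens the syn‑axial face of the exocyclic alkene, so hydrogen should arrive on the opposite face and the new methyl ends cis to the chain (4R) by steric approach control; neither kinetic attack on anomer 19 nor later equilibration would give this relationship.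

Step 14
Reactants: 21 methyl 2-[(3R,4R,6S)-3-methoxy-4,6-dimethyl-6-[(2R)-2-methyl-10-phenyldecyl]-1,2-dioxan-3-yl]acetate
Product: 23 2-[(3S,4R,6S)-3-hydroxy-4,6-dimethyl-6-[(2R)-2-methyl-10-phenyldecyl]-1,2-dioxan-3-yl]acetic acid (target), via methoxy ketal acid 22 (not isolated)
Conditions: LiOH, THF/H2O, 0 °C → rt; then 1 M HCl to pH 1, THF/H2O, 0 °C → rt
Reagents that add atoms: lithium hydroxide, [Li+].[OH-]; water, O
Why: Saponification (BAC2; both peroxide carbons are fully substituted, so Kornblum–DeLaMare cleavage is impossible) followed by acid‑catalysed ketal hydrolysis through the C3 peroxycarbenium ion; water should return under thermodynamic control to the anomer with hydroxyl axial and the acetic acid chain, C4 methyl and C7 chain equatorial (3S), and the closed hemiketal masks the β‑keto acid against decarboxylation.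

Compound list
1 | ethyl 2-[(trimethylsilyl)methyl]prop-2-enoate (catalogue compound) | CCOC(=O)C(=C)C[Si](C)(C)C | starting material
2 | 2-[(trimethylsilyl)methyl]prop-2-enoic acid | OC(=O)C(=C)C[Si](C)(C)C | intermediate
3 | 1-(1H-imidazol-1-yl)-2-[(trimethylsilyl)methyl]prop-2-en-1-one | O=C(C(=C)C[Si](C)(C)C)n1ccnc1 | intermediate
4 | methyl 3-oxo-4-[(trimethylsilyl)methyl]pent-4-enoate | COC(=O)CC(=O)C(=C)C[Si](C)(C)C | intermediate
5 | methyl 3,3-dimethoxy-4-[(trimethylsilyl)methyl]pent-4-enoate | COC(=O)CC(OC)(OC)C(=C)C[Si](C)(C)C | intermediate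
6 | methyl 3-hydroperoxy-3-methoxy-4-[(trimethylsilyl)methyl]pent-4-enoate, racemic (fragment 1) | COC(=O)CC(OC)(OO)C(=C)C[Si](C)(C)C | intermediate
7 | (R)-citronellal, (3R)-3,7-dimethyloct-6-enal | C[C@H](CCC=C(C)C)CC=O | starting material
8 | (4R)-4,8-dimethylnon-7-en-2-ol, both C2 epimers | C[C@H](CCC=C(C)C)CC(C)O | intermediate
9 | (4R)-4,8-dimethylnon-7-en-2-one | C[C@H](CCC=C(C)C)CC(C)=O | intermediate
10 | (6R)-8,8-dimethoxy-2,6-dimethylnon-2-ene | C[C@H](CCC=C(C)C)CC(C)(OC)OC | intermediate
11 | 3-[(3R)-5,5-dimethoxy-3-methylhexyl]-5,5-dimethyl-1,2,4-trioxolane | C[C@H](CCC1OOC(C)(C)O1)CC(C)(OC)OC | intermediate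
12 | (4R)-6,6-dimethoxy-4-methylheptanal | C[C@H](CCC=O)CC(C)(OC)OC | intermediate
13 | (5-bromopentyl)benzene | BrCCCCCc1ccccc1 | starting material
14 | triphenyl(5-phenylpentyl)phosphonium bromide | [Br-].c1ccc(cc1)CCCCC[P+](c1ccccc1)(c1ccccc1)c1ccccc1 | intermediate
15 | triphenyl(5-phenylpentylidene)-λ5-phosphane | c1ccc(cc1)CCCCC=P(c1ccccc1)(c1ccccc1)c1ccccc1 | intermediate
16 | (4R,7Z)-2,2-dimethoxy-4-methyl-12-phenyldodec-7-ene | C[C@H](CC/C=C\CCCCc1ccccc1)CC(C)(OC)OC | intermediate
17 | (4R)-2,2-dimethoxy-4-methyl-12-phenyldodecane (fragment 2) | C[C@H](CCCCCCCCc1ccccc1)CC(C)(OC)OC | intermediate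
18 | methyl 3-methoxy-3-{[(4R)-2-methoxy-4-methyl-12-phenyldodecan-2-yl]peroxy}-4-[(trimethylsilyl)methyl]pent-4-enoate, mixture at both ketal carbons | C[C@H](CCCCCCCCc1ccccc1)CC(C)(OC)OOC(OC)(CC(=O)OC)C(=C)C[Si](C)(C)C | intermediate
19 | methyl 2-[(3S,6S)-3-methoxy-6-methyl-4-methylidene-6-[(2R)-2-methyl-10-phenyldecyl]-1,2-dioxan-3-yl]acetate | C[C@H](CCCCCCCCc1ccccc1)C[C@@]1(C)CC(=C)[C@](OC)(CC(=O)OC)OO1 | intermediate
20 | methyl 2-[(3R,6S)-3-methoxy-6-methyl-4-methylidene-6-[(2R)-2-methyl-10-phenyldecyl]-1,2-dioxan-3-yl]acetate | C[C@H](CCCCCCCCc1ccccc1)C[C@@]1(C)CC(=C)[C@@](OC)(CC(=O)OC)OO1 | intermediate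
21 | methyl 2-[(3R,4R,6S)-3-methoxy-4,6-dimethyl-6-[(2R)-2-methyl-10-phenyldecyl]-1,2-dioxan-3-yl]acetate | C[C@H](CCCCCCCCc1ccccc1)C[C@@]1(C)C[C@@H](C)[C@@](OC)(CC(=O)OC)OO1 | intermediate
22 | 2-[(3R,4R,6S)-3-methoxy-4,6-dimethyl-6-[(2R)-2-methyl-10-phenyldecyl]-1,2-dioxan-3-yl]acetic acid | C[C@H](CCCCCCCCc1ccccc1)C[C@@]1(C)C[C@@H](C)[C@@](OC)(CC(=O)O)OO1 | intermediate
23 | 2-[(3S,4R,6S)-3-hydroxy-4,6-dimethyl-6-[(2R)-2-methyl-10-phenyldecyl]-1,2-dioxan-3-yl]acetic acid | C[C@H](CCCCCCCCc1ccccc1)C[C@@]1(C)C[C@@H](C)[C@](O)(CC(=O)O)OO1 | target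

Total step count: 14. Longest linear sequence: 10 steps (7 to 23 through steps 4–7 and 9–14).

Steps most likely to fail

Step 11. The hindered tertiary hydroperoxide may fail to exchange onto the ketal, or ionisation at C3 and acid‑induced fragmentation of the bis‑ketal peroxide may outrun ring closure. The fallback sets out from 6 and 17 and returns at 19. Ketal 17 would be hydrolysed (PPTS, acetone/H2O) to (4R)-4-methyl-12-phenyldodecan-2-one F1, and 6 would be O‑silylated (Me3SiCl, Et3N) to methyl 3-methoxy-3-[(trimethylsilyl)peroxy]-4-[(trimethylsilyl)methyl]pent-4-enoate F2. Condensation of F1 with F2 under catalytic TMSOTf in CH2Cl2 at −78 °C, the silyl peroxide–carbonyl condensation known from 1,2,4‑trioxane synthesis, would generate the C6 peroxycarbenium ion directly from the carbonyl group. No C6 methoxy group then competes with the C3 methoxy group for the Lewis acid, and the same cyclisation should give 19.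

Step 3. The delocalised C3 cation may be captured at the methylene terminus, lose a proton to the conjugated enol ether, or the new hydroperoxide may lactonise onto the ester. The fallback sets out from 5 (isolated after an Et3N quench) and 17 and returns at 18. The roles of the partners are exchanged: the ordinary dialkyl ketal 17 would be perhydrolysed (ethereal H2O2, PPTS) to (4R)-2-hydroperoxy-2-methoxy-4-methyl-12-phenyldodecane F3, a robust tertiary alkoxy hydroperoxide. F3 would then be exchanged onto ketal 5 (PPTS, 5 Å MS), so that fragment 1 never meets free hydrogen peroxide, and the resulting 18 enters the second stage of step 11.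

Step 13. Hydrogen may be delivered to the face syn to the C7 chain, giving the C4 epimer, if the axial methoxy group rather than the axial C6 substituent governs approach. The fallback sets out from 19, which the equilibrium of step 12 supplies in equal measure, and returns at 23. In 19 the axial C6 substituent is the methyl group, so whichever ring face diimide prefers in 20, 19 presents the opposite relationship to the C7 chain. Reduction of 19 under the same conditions would then give methyl 2-[(3S,4R,6S)-3-methoxy-4,6-dimethyl-6-[(2R)-2-methyl-10-phenyldecyl]-1,2-dioxan-3-yl]acetate F4. Saponification would give 2-[(3S,4R,6S)-3-methoxy-4,6-dimethyl-6-[(2R)-2-methyl-10-phenyldecyl]-1,2-dioxan-3-yl]acetic acid F5, and its acid hydrolysis converges on 23 because C3 is set thermodynamically at the end.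

Further compounds
F1 | step 11 | (4R)-4-methyl-12-phenyldodecan-2-one | C[C@H](CCCCCCCCc1ccccc1)CC(C)=O
F2 | step 11 | methyl 3-methoxy-3-[(trimethylsilyl)peroxy]-4-[(trimethylsilyl)methyl]pent-4-enoate | COC(=O)CC(OC)(OO[Si](C)(C)C)C(=C)C[Si](C)(C)C
F3 | step 3 | (4R)-2-hydroperoxy-2-methoxy-4-methyl-12-phenyldodecane | C[C@H](CCCCCCCCc1ccccc1)CC(C)(OC)OO
F4 | step 13 | methyl 2-[(3S,4R,6S)-3-methoxy-4,6-dimethyl-6-[(2R)-2-methyl-10-phenyldecyl]-1,2-dioxan-3-yl]acetate | C[C@H](CCCCCCCCc1ccccc1)C[C@@]1(C)C[C@@H](C)[C@](OC)(CC(=O)OC)OO1
F5 | step 13 | 2-[(3S,4R,6S)-3-methoxy-4,6-dimethyl-6-[(2R)-2-methyl-10-phenyldecyl]-1,2-dioxan-3-yl]acetic acid | C[C@H](CCCCCCCCc1ccccc1)C[C@@]1(C)C[C@@H](C)[C@](OC)(CC(=O)O)OO1
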